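**Plan**

Atom numbers follow the dodecadienedione chain of the target: C1 is the aryl ketone carbon, C3 the quaternary carbon, C6=C7 the E alkene, C9 the chain ketone and C10=C11 the terminal alkene. The oct-6-ene intermediates share C1–C8 with it.

- Cuts, in retrosynthetic order: both C–C bonds at C9 (C8–C9 and C9–C10) together, giving an E allylic bromide, CO and an alkenylstannane; C8–Br back to the C8 methyl of a prenyl end; aryl–C1 to an aryllithium and an aldehyde; C3–vinyl to a tertiary boronic ester; C3–B to methyl geranate.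
- Feature used: C9 is the carbonyl of an allyl vinyl ketone, held between the allylic C8H2 of the E-trisubstituted C6=C7 alkene and the alkenyl C10H=C11Me2 unit. Its β,γ-alkene drifts into conjugation with acid or base, so this ketone is built last, under neutral palladium catalysis.
- Forward: no ring is formed (the benzene ring is bought). The chain is joined in the order boron at C3, vinyl at C3, aryl ketone at C1, oxygen then bromine at C8, CO plus the C10–C12 alkenyl unit at C8, then loss of the two acetals.
- Stereochemistry: the only stereocentre, C3, is set by ligand-controlled copper-catalysed β-borylation (S boronate) and passed on with retention in the Zweifel vinylation (R quaternary carbon). The 6E alkene comes from E-selective SeO2 oxidation and is kept through bromination and carbonylation.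

Key step: step 13

Remark: methyl geranate is used as the pure 2E ester, and the antipode of the ferrocenyl bisphosphine named in step 1 is assumed to deliver boron to the Re face of C3; if a trial shows the opposite sense, its mirror image is used and nothing else changes.

**Route**

Step 1
Reactants: 1 methyl geranate [methyl (2E)-3,7-dimethylocta-2,6-dienoate]; 2 bis(pinacolato)diboron
Product: 3 methyl (3S)-3,7-dimethyl-3-(4,4,5,5-tetramethyl-1,3,2-dioxaborolan-2-yl)oct-6-enoate
Conditions: CuCl (3 mol %), NaOtBu (6 mol %), (R)-1-[(S)-2-(diphenylphosphino)ferrocenyl]ethyldicyclohexylphosphine (4 mol %), MeOH (2 equiv), THF, rt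
Reagents that add atoms: none
Why: Copper-catalysed asymmetric conjugate borylation of a β,β-disubstituted enoate, in which the ligated Cu–Bpin species adds syn across C2=C3 with boron going to the β-carbon and methanol protonates the copper enolate, the chiral bisphosphine choosing the Re face of C3 so that the stereocentre is set as S, while the isolated C6=C7 alkene is no acceptor and stays untouched.

Step 2
Reactants: 3 methyl (3S)-3,7-dimethyl-3-(4,4,5,5-tetramethyl-1,3,2-dioxaborolan-2-yl)oct-6-enoate
Product: 4 (3S)-3,7-dimethyl-3-(4,4,5,5-tetramethyl-1,3,2-dioxaborolan-2-yl)oct-6-en-1-ol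
Conditions: i-Bu2AlH (2.5 equiv), CH2Cl2, −78 → 0 °C; aq. KNaC4H4O6
Reagents that add atoms: none
Why: Ester reduction with i-Bu2AlH takes the methyl ester to the primary alcohol at low temperature, the hindered tertiary pinacol boronate and the trisubstituted alkene being inert to the hydride and the C3 centre not being involved.

Step 3
Reactants: 4 (3S)-3,7-dimethyl-3-(4,4,5,5-tetramethyl-1,3,2-dioxaborolan-2-yl)oct-6-en-1-ol
Product: 5 tert-butyl{[(3S)-3,7-dimethyl-3-(4,4,5,5-tetramethyl-1,3,2-dioxaborolan-2-yl)oct-6-en-1-yl]oxy}dimethylsilane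
Conditions: TBSCl, imidazole, CH2Cl2, rt
Reagents that add atoms: tert-butyldimethylsilyl chloride, CC(C)(C)[Si](C)(C)Cl
Why: Imidazole-promoted silyl ether formation masks the primary hydroxyl, which would otherwise quench the vinyl Grignard reagent and tie up boron as a cyclic borate in the next step.

Step 4
Reactants: 5 tert-butyl{[(3S)-3,7-dimethyl-3-(4,4,5,5-tetramethyl-1,3,2-dioxaborolan-2-yl)oct-6-en-1-yl]oxy}dimethylsilane
Product: 8 tert-butyl{[(3R)-3-ethenyl-3,7-dimethyloct-6-en-1-yl]oxy}dimethylsilane, via vinyl boronate complex 6 (not isolated), via β-iodoalkyl boronic ester 7 (not isolated)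
Conditions: CH2=CHMgBr (1.5 equiv), THF/DMSO, rt; then I2, THF, 0 °C; then NaOMe, MeOH, 0 °C → rt
Reagents that add atoms: vinylmagnesium bromide, C=C[Mg]Br
Why: Zweifel olefination, in which the vinyl Grignard reagent adds to boron, iodine activates the vinyl group of complex 6 and triggers 1,2-migration of the tertiary alkyl group from boron to carbon with retention, and methoxide-induced anti elimination of boron and iodide from 7 unveils the vinyl group, so the C3 configuration is carried over unchanged (the descriptor turns from S to R only because the priorities change) and the quaternary centre is complete.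

Step 5
Reactants: 8 tert-butyl{[(3R)-3-ethenyl-3,7-dimethyloct-6-en-1-yl]oxy}dimethylsilane
Product: 9 (3R)-3-ethenyl-3,7-dimethyloct-6-en-1-ol
Conditions: n-Bu4NF, THF, 0 °C → rt
Reagents that add atoms: none
Why: Fluoride-induced desilylation frees the primary alcohol and touches neither alkene.

Step 6
Reactants: 9 (3R)-3-ethenyl-3,7-dimethyloct-6-en-1-ol
Product: 10 (3R)-3-ethenyl-3,7-dimethyloct-6-enal
Conditions: Dess–Martin periodinane, NaHCO3, CH2Cl2, 0 °C → rt
Reagents that add atoms: none
Why: Dess–Martin oxidation of a primary alcohol stops at the aldehyde under buffered conditions, and the aldehyde has no α-stereocentre to lose.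

Step 7
Reactants: 11 4-bromoresorcinol
Product: 12 1-bromo-2,4-bis(methoxymethoxy)benzene
Conditions: MOMCl, i-Pr2NEt, CH2Cl2, 0 °C → rt
Reagents that add atoms: chloromethyl methyl ether, COCCl
Why: O-Alkylation of both phenols with chloromethyl methyl ether under amine base (acetal protection) gives ethers that survive butyllithium and the later oxidations and whose ortho oxygen helps stabilise the aryllithium.

Step 8
Reactants: 12 1-bromo-2,4-bis(methoxymethoxy)benzene; 10 (3R)-3-ethenyl-3,7-dimethyloct-6-enal
Product: 14 (3R)-1-[2,4-bis(methoxymethoxy)phenyl]-3-ethenyl-3,7-dimethyloct-6-en-1-ol (both C1 epimers), via [2,4-bis(methoxymethoxy)phenyl]lithium 13 (not isolated)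
Conditions: 12 (1.3 equiv), n-BuLi, THF, −78 °C; then 10, −78 → −40 °C; H2O
Reagents that add atoms: none
Why: Bromine–lithium exchange outruns any attack on the acetals and aryllithium 13 adds 1,2 to aldehyde 10 (organolithium carbonyl addition), joining the ring to C1 at the former C–Br carbon so that the oxygens sit ortho and para, while the new carbinol centre forms without control and is erased in step 9.

Step 9
Reactants: 14 (3R)-1-[2,4-bis(methoxymethoxy)phenyl]-3-ethenyl-3,7-dimethyloct-6-en-1-ol
Product: 15 (3R)-1-[2,4-bis(methoxymethoxy)phenyl]-3-ethenyl-3,7-dimethyloct-6-en-1-one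
Conditions: Dess–Martin periodinane, NaHCO3, CH2Cl2, 0 °C → rt
Reagents that add atoms: none
Why: Dess–Martin oxidation of the benzylic secondary alcohol gives the aryl ketone and merges both C1 epimers, with bicarbonate shielding the acetals from the acetic acid released.

Step 10
Reactants: 15 (3R)-1-[2,4-bis(methoxymethoxy)phenyl]-3-ethenyl-3,7-dimethyloct-6-en-1-one
Product: 16 (3R,6E)-1-[2,4-bis(methoxymethoxy)phenyl]-3-ethenyl-8-hydroxy-3,7-dimethyloct-6-en-1-one
Conditions: SeO2 (0.3 equiv), t-BuOOH (3 equiv), CH2Cl2, 0 °C → rt, stopped at partial conversion, recovered 15 recycled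
Reagents that add atoms: selenium dioxide, O=[Se]=O (oxygen carrier); tert-butyl hydroperoxide, CC(C)(C)OO (terminal oxidant)
Why: Catalytic SeO2 allylic oxidation with t-BuOOH as reoxidant (ene reaction followed by [2,3]-sigmatropic shift) hydroxylates the methyl group trans to the chain at the more substituted alkene terminus, which gives the 6E allylic alcohol, while the C3 vinyl group has no allylic hydrogen and the hindered, electron-rich aryl ketone should enolise too slowly at room temperature to be oxidised.

Step 11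
Reactants: 16 (3R,6E)-1-[2,4-bis(methoxymethoxy)phenyl]-3-ethenyl-8-hydroxy-3,7-dimethyloct-6-en-1-one
Product: 17 (3R,6E)-1-[2,4-bis(methoxymethoxy)phenyl]-8-bromo-3-ethenyl-3,7-dimethyloct-6-en-1-one
Conditions: CBr4, PPh3, 2,6-lutidine, CH2Cl2, −20 → 0 °C
Reagents that add atoms: carbon tetrabromide, BrC(Br)(Br)Br
Why: Appel bromination converts the primary allylic alcohol to the bromide by SN2 displacement of the oxyphosphonium group under essentially neutral conditions, so the 6E geometry, the ketone and the acetals are kept.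

Step 12
Reactants: 18 2-methylprop-1-enylmagnesium bromide; 19 tributyltin chloride
Product: 20 tributyl(2-methylprop-1-enyl)stannane
Conditions: THF, 0 °C → rt
Reagents that add atoms: none
Why: Transmetalation of the alkenyl Grignard reagent to tin (nucleophilic substitution at tin) gives the air-stable alkenylstannane, which has no geometry to control because its β-carbon carries two methyl groups.

Step 13
Reactants: 17 (3R,6E)-1-[2,4-bis(methoxymethoxy)phenyl]-8-bromo-3-ethenyl-3,7-dimethyloct-6-en-1-one; 20 tributyl(2-methylprop-1-enyl)stannane; 21 carbon monoxide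
Product: 22 (3R,6E)-1-[2,4-bis(methoxymethoxy)phenyl]-3-ethenyl-3,7,11-trimethyldodeca-6,10-diene-1,9-dione
Conditions: Pd(PPh3)4 (5 mol %), CO (3 atm), THF, 50 °C
Reagents that add atoms: none
Why: Zerovalent palladium from Pd(PPh3)4 ionises the allylic C8–Br bond of 17 to an η3-allyl complex of divalent palladium, CO inserts at the primary C8 terminus to give an acyl complex, stannane 20 hands over its 2-methylprop-1-enyl group, and reductive elimination forges C8–C9 and C9–C10 and returns zerovalent palladium. The closest known reaction type is the carbonylative Stille coupling of allyl halides with alkenylstannanes to give allyl vinyl ketones. No ring closes and no stereocentre forms, the C3 centre being a spectator. The step needs acylation at the primary terminus with the 6E geometry kept, which the less hindered CH2 end of the allyl ligand secures, and it needs CO insertion to outrun direct allyl–alkenyl coupling, which the CO pressure and the slow transmetalation of the β,β-disubstituted alkenylstannane favour. Because the medium contains neither acid nor base, the new β,γ-alkene is not pushed into conjugation, and the C3 vinyl group (no allylic leaving group), the aryl ketone and the acetals stay untouched.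

Step 14
Reactants: 22 (3R,6E)-1-[2,4-bis(methoxymethoxy)phenyl]-3-ethenyl-3,7,11-trimethyldodeca-6,10-diene-1,9-dione
Product: 23 (3R,6E)-1-(2,4-dihydroxyphenyl)-3-ethenyl-3,7,11-trimethyldodeca-6,10-diene-1,9-dione (CNP0208188.1)
Conditions: dilute HCl, MeOH/THF, rt
Reagents that add atoms: none
Why: Acid-catalysed acetal cleavage (transacetalisation to methanol) removes both methoxymethyl groups at room temperature, the ortho one helped by the neighbouring carbonyl, with acid dilute enough that enolisation of the C9 ketone towards C8, the path by which the C6=C7 bond would move into conjugation, should stay slow.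

**Compound list**

1 | methyl geranate, methyl (2E)-3,7-dimethylocta-2,6-dienoate | COC(=O)/C=C(\C)CCC=C(C)C | starting material
2 | bis(pinacolato)diboron | CC1(C)OB(OC1(C)C)B1OC(C)(C)C(C)(C)O1 | starting material
3 | methyl (3S)-3,7-dimethyl-3-(4,4,5,5-tetramethyl-1,3,2-dioxaborolan-2-yl)oct-6-enoate | CC1(C)OB(OC1(C)C)[C@](C)(CCC=C(C)C)CC(=O)OC | intermediate
4 | (3S)-3,7-dimethyl-3-(4,4,5,5-tetramethyl-1,3,2-dioxaborolan-2-yl)oct-6-en-1-ol | CC1(C)OB(OC1(C)C)[C@](C)(CCC=C(C)C)CCO | intermediate
5 | tert-butyl{[(3S)-3,7-dimethyl-3-(4,4,5,5-tetramethyl-1,3,2-dioxaborolan-2-yl)oct-6-en-1-yl]oxy}dimethylsilane | CC1(C)OB(OC1(C)C)[C@](C)(CCC=C(C)C)CCO[Si](C)(C)C(C)(C)C | intermediate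
6 | bromomagnesium vinyl boronate complex of 5 (vinyl on tetracoordinate boron, C3 unchanged) | C=C[B-]1(OC(C)(C)C(C)(C)O1)[C@](C)(CCC=C(C)C)CCO[Si](C)(C)C(C)(C)C.[Mg+2].[Br-] | intermediate
7 | β-iodoalkyl boronic ester after 1,2-migration: the quaternary carbon of 8 carrying CH(Bpin)CH2I in place of vinyl (quaternary centre unchanged, CH–B centre undefined) | ICC(B1OC(C)(C)C(C)(C)O1)[C@](C)(CCC=C(C)C)CCO[Si](C)(C)C(C)(C)C | intermediate
8 | tert-butyl{[(3R)-3-ethenyl-3,7-dimethyloct-6-en-1-yl]oxy}dimethylsilane | C=C[C@](C)(CCC=C(C)C)CCO[Si](C)(C)C(C)(C)C | intermediate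
9 | (3R)-3-ethenyl-3,7-dimethyloct-6-en-1-ol | C=C[C@](C)(CCC=C(C)C)CCO | intermediate
10 | (3R)-3-ethenyl-3,7-dimethyloct-6-enal | C=C[C@](C)(CCC=C(C)C)CC=O | intermediate
11 | 4-bromoresorcinol | Oc1ccc(Br)c(O)c1 | starting material
12 | 1-bromo-2,4-bis(methoxymethoxy)benzene | COCOc1ccc(Br)c(OCOC)c1 | intermediate
13 | [2,4-bis(methoxymethoxy)phenyl]lithium | [Li]c1ccc(OCOC)cc1OCOC | intermediate
14 | (3R)-1-[2,4-bis(methoxymethoxy)phenyl]-3-ethenyl-3,7-dimethyloct-6-en-1-ol (C1 epimer mixture) | C=C[C@](C)(CCC=C(C)C)CC(O)c1ccc(OCOC)cc1OCOC | intermediate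
15 | (3R)-1-[2,4-bis(methoxymethoxy)phenyl]-3-ethenyl-3,7-dimethyloct-6-en-1-one | C=C[C@](C)(CCC=C(C)C)CC(=O)c1ccc(OCOC)cc1OCOC | intermediate
16 | (3R,6E)-1-[2,4-bis(methoxymethoxy)phenyl]-3-ethenyl-8-hydroxy-3,7-dimethyloct-6-en-1-one | C=C[C@](C)(CC/C=C(\C)CO)CC(=O)c1ccc(OCOC)cc1OCOC | intermediate
17 | (3R,6E)-1-[2,4-bis(methoxymethoxy)phenyl]-8-bromo-3-ethenyl-3,7-dimethyloct-6-en-1-one | C=C[C@](C)(CC/C=C(\C)CBr)CC(=O)c1ccc(OCOC)cc1OCOC | intermediate
18 | 2-methylprop-1-enylmagnesium bromide | CC(C)=C[Mg]Br | starting material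
19 | tributyltin chloride | CCCC[Sn](Cl)(CCCC)CCCC | starting material
20 | tributyl(2-methylprop-1-enyl)stannane | CCCC[Sn](CCCC)(CCCC)C=C(C)C | intermediate
21 | carbon monoxide | [C-]#[O+] | starting material
22 | (3R,6E)-1-[2,4-bis(methoxymethoxy)phenyl]-3-ethenyl-3,7,11-trimethyldodeca-6,10-diene-1,9-dione | C=C[C@](C)(CC/C=C(\C)CC(=O)C=C(C)C)CC(=O)c1ccc(OCOC)cc1OCOC | intermediate
23 | (3R,6E)-1-(2,4-dihydroxyphenyl)-3-ethenyl-3,7,11-trimethyldodeca-6,10-diene-1,9-dione | C=C[C@](C)(CC/C=C(\C)CC(=O)C=C(C)C)CC(=O)c1ccc(O)cc1O | target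

**Step count**

Total: 14 steps (steps 7 and 12 prepare the two coupling partners). Longest linear sequence: 12 steps from methyl geranate (steps 1–6, 8–11, 13, 14).

**Steps most likely to fail, with fallbacks**

Step 13. The allyl and alkenyl groups may couple directly before CO is taken up, or the freshly formed β,γ-double bond may migrate into conjugation on the metal. The fallback makes the C9 ketone without CO. Bromide 17 would be coupled with 2-methylbut-3-yn-2-ol through its copper acetylide (CuI, K2CO3, NaI, DMF, rt), substituting at the primary allylic carbon to give the skipped enynol (3R,6E)-1-[2,4-bis(methoxymethoxy)phenyl]-3-ethenyl-11-hydroxy-3,7,11-trimethyldodec-6-en-9-yn-1-one F1. A gold-catalysed Meyer–Schuster rearrangement (Ph3PAuNTf2, MeOH, toluene, rt) would then turn the tertiary propargylic alcohol into the 2-methylprop-1-enyl ketone, returning to 22.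

Step 10. The allylic oxidation may run on to the enal, may attack the CH2 next to the aryl ketone, or may cost an acetal through the acidic selenium species. The fallback installs the C8 oxygen before the aryl ketone exists, setting out from silyl ether 8 and returning at 16.
- SeO2/t-BuOOH in CH2Cl2, then NaBH4 in MeOH (no ketone is present, so any enal can be reduced back freely), should give (2E,6R)-8-[(tert-butyldimethylsilyl)oxy]-6-ethenyl-2,6-dimethyloct-2-en-1-ol F2.
- NaH and 4-methoxybenzyl chloride in THF/DMF should give tert-butyl{[(3R,6E)-3-ethenyl-8-[(4-methoxybenzyl)oxy]-3,7-dimethyloct-6-en-1-yl]oxy}dimethylsilane F3.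
- n-Bu4NF should free (3R,6E)-3-ethenyl-8-[(4-methoxybenzyl)oxy]-3,7-dimethyloct-6-en-1-ol F4.
- Dess–Martin oxidation should give (3R,6E)-3-ethenyl-8-[(4-methoxybenzyl)oxy]-3,7-dimethyloct-6-enal F5.
- Aryllithium 13 should add to give (3R,6E)-1-[2,4-bis(methoxymethoxy)phenyl]-3-ethenyl-8-[(4-methoxybenzyl)oxy]-3,7-dimethyloct-6-en-1-ol F6.
- A second Dess–Martin oxidation should give (3R,6E)-1-[2,4-bis(methoxymethoxy)phenyl]-3-ethenyl-8-[(4-methoxybenzyl)oxy]-3,7-dimethyloct-6-en-1-one F7.
- DDQ in wet CH2Cl2 should remove the 4-methoxybenzyl group and return to allylic alcohol 16.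

Step 14. Acid-promoted enolisation may move the C6=C7 bond into conjugation with the C9 ketone, or methanol may add to the enone, before the para acetal has gone. The fallback removes the acetals before the sensitive ketone is made. Allylic alcohol 16 would be treated with HCl in MeOH to give the triol (3R,6E)-1-(2,4-dihydroxyphenyl)-3-ethenyl-8-hydroxy-3,7-dimethyloct-6-en-1-one F8. Appel bromination (CBr4, PPh3, CH2Cl2, 0 °C), which leaves phenols alone, should give (3R,6E)-8-bromo-1-(2,4-dihydroxyphenyl)-3-ethenyl-3,7-dimethyloct-6-en-1-one F9, to be used at once. The carbonylative coupling of F9 with stannane 20 and CO under Pd(PPh3)4, run without base so the phenols are not allylated, would then give target 23 directly.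

**Further compounds**

F1 | step 13 | (3R,6E)-1-[2,4-bis(methoxymethoxy)phenyl]-3-ethenyl-11-hydroxy-3,7,11-trimethyldodec-6-en-9-yn-1-one | C=C[C@](C)(CC/C=C(\C)CC#CC(C)(C)O)CC(=O)c1ccc(OCOC)cc1OCOC
F2 | step 10 | (2E,6R)-8-[(tert-butyldimethylsilyl)oxy]-6-ethenyl-2,6-dimethyloct-2-en-1-ol | C=C[C@](C)(CC/C=C(\C)CO)CCO[Si](C)(C)C(C)(C)C
F3 | step 10 | tert-butyl{[(3R,6E)-3-ethenyl-8-[(4-methoxybenzyl)oxy]-3,7-dimethyloct-6-en-1-yl]oxy}dimethylsilane | C=C[C@](C)(CC/C=C(\C)COCc1ccc(OC)cc1)CCO[Si](C)(C)C(C)(C)C
F4 | step 10 | (3R,6E)-3-ethenyl-8-[(4-methoxybenzyl)oxy]-3,7-dimethyloct-6-en-1-ol | C=C[C@](C)(CC/C=C(\C)COCc1ccc(OC)cc1)CCO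
F5 | step 10 | (3R,6E)-3-ethenyl-8-[(4-methoxybenzyl)oxy]-3,7-dimethyloct-6-enal | C=C[C@](C)(CC/C=C(\C)COCc1ccc(OC)cc1)CC=O
F6 | step 10 | (3R,6E)-1-[2,4-bis(methoxymethoxy)phenyl]-3-ethenyl-8-[(4-methoxybenzyl)oxy]-3,7-dimethyloct-6-en-1-ol (C1 epimer mixture) | C=C[C@](C)(CC/C=C(\C)COCc1ccc(OC)cc1)CC(O)c1ccc(OCOC)cc1OCOC
F7 | step 10 | (3R,6E)-1-[2,4-bis(methoxymethoxy)phenyl]-3-ethenyl-8-[(4-methoxybenzyl)oxy]-3,7-dimethyloct-6-en-1-one | C=C[C@](C)(CC/C=C(\C)COCc1ccc(OC)cc1)CC(=O)c1ccc(OCOC)cc1OCOC
F8 | step 14 | (3R,6E)-1-(2,4-dihydroxyphenyl)-3-ethenyl-8-hydroxy-3,7-dimethyloct-6-en-1-one | C=C[C@](C)(CC/C=C(\C)CO)CC(=O)c1ccc(O)cc1O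
F9 | step 14 | (3R,6E)-8-bromo-1-(2,4-dihydroxyphenyl)-3-ethenyl-3,7-dimethyloct-6-en-1-one | C=C[C@](C)(CC/C=C(\C)CBr)CC(=O)c1ccc(O)cc1O
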